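**Assumption:** the target is taken as the (2S,3E) acid encoded by the SMILES. In the new nickel step, the ligand enantiomer that gives the 2S product is meant; the sense must be checked on first use against auxiliary-derived material from the fallback.

## Retrosynthetic overview

- No ring is formed; the only ring (the para-substituted phenol) is bought. The work is one stereocentre (C2), one E-trisubstituted alkene (C3=C4) and an 18-methylene tether.
- Target acid ⇐ its phenyl ester, by peroxide-assisted acyl cleavage in the last step.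
- C2–C3 bond (key, new): 4-(icos-19-yn-1-yl)phenol plus racemic phenyl 2-bromopropanoate, by methylalumination (E alkene, C4 methyl) then enantioconvergent NiBr2/bis(oxazoline) alkenylation (C2).
- Alkyne ⇐ Li2CuCl4-catalysed sp3–sp3 Grignard coupling of an aryl-C12 bromide with a C8 silyl bromoalkyne, then global desilylation.
- Aryl-C12 bromide ⇐ aryl Grignard reagent plus 1,12-dibromododecane.

## Route

**Step 1**
Reactants: 1 8-bromooct-1-yne
Product: 3 (8-bromooct-1-yn-1-yl)trimethylsilane, via lithium acetylide 2 (not isolated)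
Conditions: n-BuLi (1.0 equiv), THF, −78 °C; Me3SiCl, −78 °C → rt
Reagents that add atoms: chlorotrimethylsilane, C[Si](C)(C)Cl
Why: Deprotonation of the terminal alkyne is much faster than any reaction of n-BuLi with the primary bromide at −78 °C, and C-silylation of the acetylide masks the acidic C–H for the later Grignard coupling.

**Step 2**
Reactants: 4 (4-bromophenoxy)(tert-butyl)dimethylsilane; 5 1,12-dibromododecane
Product: 7 [4-(12-bromododecyl)phenoxy](tert-butyl)dimethylsilane, via aryl Grignard reagent 6 (not isolated)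
Conditions: Mg, THF, reflux; then added slowly to 5 (3 equiv), Li2CuCl4 (3 mol %), THF, −10 °C → rt
Reagents that add atoms: none
Why: Li2CuCl4-catalysed (Kochi-type) coupling of an aryl Grignard reagent with a primary alkyl bromide, where slow addition to excess dibromide keeps substitution to one end and the aryl silyl ether is inert.

**Step 3**
Reactants: 7 [4-(12-bromododecyl)phenoxy](tert-butyl)dimethylsilane; 3 (8-bromooct-1-yn-1-yl)trimethylsilane
Product: 9 tert-butyldimethyl{4-[20-(trimethylsilyl)icos-19-yn-1-yl]phenoxy}silane, via alkyl Grignard reagent 8 (not isolated)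
Conditions: Mg, THF, 45 °C (1.2 equiv of 8); then 3, Li2CuCl4 (3 mol %), THF/NMP, −10 °C → rt
Reagents that add atoms: none
Why: Li2CuCl4-catalysed sp3–sp3 Grignard cross-coupling (Kochi type) of two primary partners tolerates the silyl ether and the silylalkyne and completes the 18-methylene tether (12 + 6).

**Step 4**
Reactants: 9 tert-butyldimethyl{4-[20-(trimethylsilyl)icos-19-yn-1-yl]phenoxy}silane
Product: 10 4-(icos-19-yn-1-yl)phenol
Conditions: Bu4NF·3H2O (2.5 equiv), THF, 0 °C → rt
Reagents that add atoms: none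
Why: Fluoride-driven desilylation cleaves the aryl O–Si and the alkynyl C–Si bonds in one operation, freeing the phenol and the terminal alkyne needed for carbometalation.

**Step 5**
Reactants: 11 2-bromopropanoyl bromide (racemic); 12 phenol
Product: 13 phenyl 2-bromopropanoate (racemic)
Conditions: pyridine, CH2Cl2, 0 °C
Reagents that add atoms: none
Why: O-Acylation of phenol by the acid bromide with pyridine as acid scavenger is selective because the acyl C–Br is far more electrophilic than the secondary C–Br.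

**Step 6**
Reactants: 10 4-(icos-19-yn-1-yl)phenol; 13 phenyl 2-bromopropanoate (racemic, 1.5 equiv)
Product: 15 phenyl (2S,3E)-22-(4-hydroxyphenyl)-2,4-dimethyldocos-3-enoate, via alkenylalane 14 (not isolated)
Conditions: Me3Al (3.0 equiv), (C5H5)2ZrCl2 (0.25 equiv), CH2Cl2, 0 °C → rt; volatiles removed in vacuo; then 13, NiBr2·MeOCH2CH2OMe (10 mol %), 2,2'-(propane-2,2-diyl)bis(4-phenyl-4,5-dihydrooxazole) (13 mol %, enantiomer that gives the 2S ester), THF, −10 °C; cold 1 M HCl work-up
Reagents that add atoms: trimethylaluminium, C[Al](C)C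
Why: Proposed new method: (C5H5)2ZrCl2-catalysed syn-methylalumination (Negishi carboalumination) of the terminal alkyne, with the phenol masked in the flask as its dimethylaluminium phenoxide, fixes the E alkene and the C4 methyl group, and alkenylalane 14 then serves directly as the nucleophile in a NiBr2/bis(oxazoline)-catalysed enantioconvergent alkenylation of racemic 13, in which Al-to-Ni transmetalation gives a chiral monovalent alkenylnickel complex that abstracts bromine from either enantiomer of 13, the planar α-ester radical is captured by the divalent alkenylnickel bromide, and C–C reductive elimination from trivalent nickel (alkene geometry retained) sets C2 under ligand control; the closest known reaction type is the nickel-catalysed enantioconvergent coupling of racemic α-halo carbonyl compounds with alkenylzirconium, alkenylzinc or alkenylsilicon reagents, whereas an alkenylalane made in the same flask by carboalumination has not been used as the nucleophile.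

**Step 7**
Reactants: 15 phenyl (2S,3E)-22-(4-hydroxyphenyl)-2,4-dimethyldocos-3-enoate
Product: 17 (2S,3E)-22-(4-hydroxyphenyl)-2,4-dimethyldocos-3-enoic acid, via peroxy acid 16 (not isolated)
Conditions: LiOH (3 equiv), 30% H2O2 (6 equiv), THF/H2O 3:1, 0 °C; aq. Na2SO3; 1 M HCl to pH 3
Reagents that add atoms: hydrogen peroxide, OO
Why: Hydroperoxide, a strong nucleophile of low basicity, attacks the activated phenyl ester at 0 °C (as in peroxide-mediated cleavage of acyl oxazolidinones), so C2 is not deprotonated and the alkene does not move into conjugation, and sulfite reduces the percarboxylate before acidification.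

## Compound list

1 | 8-bromooct-1-yne | C#CCCCCCCBr | starting material
2 | (8-bromooct-1-yn-1-yl)lithium | [Li]C#CCCCCCCBr | intermediate
3 | (8-bromooct-1-yn-1-yl)trimethylsilane | C[Si](C)(C)C#CCCCCCCBr | intermediate
4 | (4-bromophenoxy)(tert-butyl)dimethylsilane | CC(C)(C)[Si](C)(C)Oc1ccc(Br)cc1 | starting material
5 | 1,12-dibromododecane | BrCCCCCCCCCCCCBr | starting material
6 | [4-(tert-butyldimethylsilyloxy)phenyl]magnesium bromide | CC(C)(C)[Si](C)(C)Oc1ccc([Mg]Br)cc1 | intermediate
7 | [4-(12-bromododecyl)phenoxy](tert-butyl)dimethylsilane | CC(C)(C)[Si](C)(C)Oc1ccc(CCCCCCCCCCCCBr)cc1 | intermediate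
8 | {12-[4-(tert-butyldimethylsilyloxy)phenyl]dodecyl}magnesium bromide | CC(C)(C)[Si](C)(C)Oc1ccc(CCCCCCCCCCCC[Mg]Br)cc1 | intermediate
9 | tert-butyldimethyl{4-[20-(trimethylsilyl)icos-19-yn-1-yl]phenoxy}silane | CC(C)(C)[Si](C)(C)Oc1ccc(CCCCCCCCCCCCCCCCCCC#C[Si](C)(C)C)cc1 | intermediate
10 | 4-(icos-19-yn-1-yl)phenol | C#CCCCCCCCCCCCCCCCCCCc1ccc(O)cc1 | intermediate
11 | 2-bromopropanoyl bromide (racemic) | CC(Br)C(=O)Br | starting material
12 | phenol | Oc1ccccc1 | starting material
13 | phenyl 2-bromopropanoate (racemic) | CC(Br)C(=O)Oc1ccccc1 | intermediate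
14 | {(1E)-20-[4-(dimethylalumanyloxy)phenyl]-2-methylicos-1-en-1-yl}dimethylalumane | C[Al](C)/C=C(\C)CCCCCCCCCCCCCCCCCCc1ccc(O[Al](C)C)cc1 | intermediate
15 | phenyl (2S,3E)-22-(4-hydroxyphenyl)-2,4-dimethyldocos-3-enoate | C/C(=C\[C@H](C)C(=O)Oc1ccccc1)CCCCCCCCCCCCCCCCCCc1ccc(O)cc1 | intermediate
16 | (2S,3E)-22-(4-hydroxyphenyl)-2,4-dimethyldocos-3-eneperoxoic acid | C/C(=C\[C@H](C)C(=O)OO)CCCCCCCCCCCCCCCCCCc1ccc(O)cc1 | intermediate
17 | (2S,3E)-22-(4-hydroxyphenyl)-2,4-dimethyldocos-3-enoic acid | C/C(=C\[C@H](C)C(=O)O)CCCCCCCCCCCCCCCCCCc1ccc(O)cc1 | target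

## Summary

Total step count: 7. Longest linear sequence: 5 steps (steps 2, 3, 4, 6, 7, from 4 to 17).

**Three steps most likely to fail**

**Step 6 (proposed new step).** Risks are slow Al-to-Ni transmetalation, competing methyl transfer from aluminium, and insufficient enantioselectivity. The fallback uses only known chemistry, sets out from 10 and comes back at 17.
- Silylation of 10 (i-Pr3SiCl, imidazole, DMF) gives triisopropyl[4-(icos-19-yn-1-yl)phenoxy]silane F1.
- Methylalumination (Me3Al, (C5H5)2ZrCl2, CH2Cl2) gives the alkenylalane F2. n-BuLi converts it into the lithium alkenylaluminate F3, which opens ethylene oxide to give (3E)-4-methyl-22-[4-(triisopropylsilyloxy)phenyl]docos-3-en-1-ol F4.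
- Dess–Martin oxidation gives the aldehyde (3E)-4-methyl-22-[4-(triisopropylsilyloxy)phenyl]docos-3-enal F5, used crude. Pinnick oxidation (NaClO2, NaH2PO4, 2-methylbut-2-ene) gives (3E)-4-methyl-22-[4-(triisopropylsilyloxy)phenyl]docos-3-enoic acid F6.
- Pivaloyl chloride and Et3N give the mixed pivalic anhydride F7. This acylates (4S)-4-benzyl-1,3-oxazolidin-2-one (LiCl, Et3N, THF) to give the imide (4S)-4-benzyl-3-{(3E)-4-methyl-22-[4-(triisopropylsilyloxy)phenyl]docos-3-enoyl}-1,3-oxazolidin-2-one F8.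
- NaN(SiMe3)2 at −78 °C gives the chelated sodium Z-enolate F9. MeI alkylates it at the α-carbon on the face away from the benzyl group (Evans alkylation), giving (4S)-4-benzyl-3-{(2S,3E)-2,4-dimethyl-22-[4-(triisopropylsilyloxy)phenyl]docos-3-enoyl}-1,3-oxazolidin-2-one F10.
- LiOH/H2O2 gives the peroxy acid (2S,3E)-2,4-dimethyl-22-[4-(triisopropylsilyloxy)phenyl]docos-3-eneperoxoic acid F11 and, after Na2SO3, (2S,3E)-2,4-dimethyl-22-[4-(triisopropylsilyloxy)phenyl]docos-3-enoic acid F12. Bu4NF in THF then gives 17.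

**Step 7.** The C2–H is allylic and α to an activated ester, so any epimerisation or conjugation at the last step is costly. The fallback removes nucleophilic acyl cleavage altogether; it sets out from 10 (with 11 as source of the ester) and comes back at 17, but it still relies on the new nickel coupling.
- Esterification of 11 with 2-(trimethylsilyl)ethanol (pyridine, CH2Cl2) gives racemic 2-(trimethylsilyl)ethyl 2-bromopropanoate F13.
- Used in place of 13 under the step 6 conditions (through alkenylalane 14), it gives 2-(trimethylsilyl)ethyl (2S,3E)-22-(4-hydroxyphenyl)-2,4-dimethyldocos-3-enoate F14.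
- Tris(dimethylamino)sulfonium difluorotrimethylsilicate in DMF at 0 °C attacks silicon and expels ethene, so nothing acts at the carbonyl group and 17 is released directly.

**Step 2.** Risks are double arylation of the dibromide, biaryl formation and sluggish aryl transfer from copper. The fallback replaces the Grignard coupling by an alkyne coupling; it sets out from 4 and comes back at 7.
- Sonogashira coupling of 4 with dodec-11-yn-1-ol (PdCl2(PhCN)2, P(t-Bu)3, CuI, i-Pr2NH, dioxane, rt) gives 12-[4-(tert-butyldimethylsilyloxy)phenyl]dodec-11-yn-1-ol F15.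
- Hydrogenation (H2, palladium on carbon, EtOAc) gives 12-[4-(tert-butyldimethylsilyloxy)phenyl]dodecan-1-ol F16.
- Appel bromination (CBr4, PPh3, CH2Cl2, 0 °C) gives 7.

## Further compounds

F1 | step 6 | triisopropyl[4-(icos-19-yn-1-yl)phenoxy]silane | C#CCCCCCCCCCCCCCCCCCCc1ccc(O[Si](C(C)C)(C(C)C)C(C)C)cc1
F2 | step 6 | dimethyl{(1E)-2-methyl-20-[4-(triisopropylsilyloxy)phenyl]icos-1-en-1-yl}alumane (alkenylalane) | C[Al](C)/C=C(\C)CCCCCCCCCCCCCCCCCCc1ccc(O[Si](C(C)C)(C(C)C)C(C)C)cc1
F3 | step 6 | lithium butyl(dimethyl){(1E)-2-methyl-20-[4-(triisopropylsilyloxy)phenyl]icos-1-en-1-yl}aluminate | [Li+].CCCC[Al-](C)(C)/C=C(\C)CCCCCCCCCCCCCCCCCCc1ccc(O[Si](C(C)C)(C(C)C)C(C)C)cc1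
F4 | step 6 | (3E)-4-methyl-22-[4-(triisopropylsilyloxy)phenyl]docos-3-en-1-ol | OCC/C=C(\C)CCCCCCCCCCCCCCCCCCc1ccc(O[Si](C(C)C)(C(C)C)C(C)C)cc1
F5 | step 6 | (3E)-4-methyl-22-[4-(triisopropylsilyloxy)phenyl]docos-3-enal | O=CC/C=C(\C)CCCCCCCCCCCCCCCCCCc1ccc(O[Si](C(C)C)(C(C)C)C(C)C)cc1
F6 | step 6 | (3E)-4-methyl-22-[4-(triisopropylsilyloxy)phenyl]docos-3-enoic acid | OC(=O)C/C=C(\C)CCCCCCCCCCCCCCCCCCc1ccc(O[Si](C(C)C)(C(C)C)C(C)C)cc1
F7 | step 6 | (3E)-4-methyl-22-[4-(triisopropylsilyloxy)phenyl]docos-3-enoic pivalic anhydride | CC(C)(C)C(=O)OC(=O)C/C=C(\C)CCCCCCCCCCCCCCCCCCc1ccc(O[Si](C(C)C)(C(C)C)C(C)C)cc1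
F8 | step 6 | (4S)-4-benzyl-3-{(3E)-4-methyl-22-[4-(triisopropylsilyloxy)phenyl]docos-3-enoyl}-1,3-oxazolidin-2-one | O=C1OC[C@H](Cc2ccccc2)N1C(=O)C/C=C(\C)CCCCCCCCCCCCCCCCCCc1ccc(O[Si](C(C)C)(C(C)C)C(C)C)cc1
F9 | step 6 | sodium Z-enolate of F8 | [Na+].[O-]/C(=C\C=C(/C)CCCCCCCCCCCCCCCCCCc1ccc(O[Si](C(C)C)(C(C)C)C(C)C)cc1)N1C(=O)OC[C@@H]1Cc1ccccc1
F10 | step 6 | (4S)-4-benzyl-3-{(2S,3E)-2,4-dimethyl-22-[4-(triisopropylsilyloxy)phenyl]docos-3-enoyl}-1,3-oxazolidin-2-one | C/C(=C\[C@H](C)C(=O)N1C(=O)OC[C@@H]1Cc1ccccc1)CCCCCCCCCCCCCCCCCCc1ccc(O[Si](C(C)C)(C(C)C)C(C)C)cc1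
F11 | step 6 | (2S,3E)-2,4-dimethyl-22-[4-(triisopropylsilyloxy)phenyl]docos-3-eneperoxoic acid | C/C(=C\[C@H](C)C(=O)OO)CCCCCCCCCCCCCCCCCCc1ccc(O[Si](C(C)C)(C(C)C)C(C)C)cc1
F12 | step 6 | (2S,3E)-2,4-dimethyl-22-[4-(triisopropylsilyloxy)phenyl]docos-3-enoic acid | C/C(=C\[C@H](C)C(=O)O)CCCCCCCCCCCCCCCCCCc1ccc(O[Si](C(C)C)(C(C)C)C(C)C)cc1
F13 | step 7 | 2-(trimethylsilyl)ethyl 2-bromopropanoate (racemic) | CC(Br)C(=O)OCC[Si](C)(C)C
F14 | step 7 | 2-(trimethylsilyl)ethyl (2S,3E)-22-(4-hydroxyphenyl)-2,4-dimethyldocos-3-enoate | C/C(=C\[C@H](C)C(=O)OCC[Si](C)(C)C)CCCCCCCCCCCCCCCCCCc1ccc(O)cc1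
F15 | step 2 | 12-[4-(tert-butyldimethylsilyloxy)phenyl]dodec-11-yn-1-ol | OCCCCCCCCCCC#Cc1ccc(O[Si](C)(C)C(C)(C)C)cc1
F16 | step 2 | 12-[4-(tert-butyldimethylsilyloxy)phenyl]dodecan-1-ol | OCCCCCCCCCCCCc1ccc(O[Si](C)(C)C(C)(C)C)cc1
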